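Sunday's run stood at L = 0.290 after 20.0 h, where L is the natural logarithm of electrophile charged over electrophile left.

| flask | electrophile | nucleophile | protic impurity | remark | time |
|---|---|---|---|---|---|
| Sunday's | 1.4 M | 1.4 M | 0.70 M | run made earlier |  |
| Monday's | 1.4 M | 2 M | 0.70 M | run made earlier |  |
| Saturday's | 1.4 M | 2.3 M | 0.70 M | run made earlier |  |
| gamma | 1.4 M | 2.70 M | 0.700 M |  | 25 h |
| epsilon | 1.4 M | 1.30 M | 0.700 M |  | 25 h |

| run | time / h | electrophile / % | product / % |
|---|---|---|---|
| Sunday's | 4.00 | 87.9 | 11.9 |
| Sunday's | 8.00 | 82.5 | 17.3 |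
| Sunday's | 10.0 | 80.2 | 19.7 |
| Sunday's | 15.0 | 76.5 | 23.1 |
| Sunday's | 20.0 | 74.8 | 25.1 |
| Monday's | 1.33 | 93.1 | 7.0 |
| Monday's | 2.50 | 88.6 | 11.8 |
| Monday's | 5.00 | 81.0 | 18.9 |
| Monday's | 10.0 | 72.3 | 27.8 |
| Monday's | 20.0 | 63.1 | 37.5 |
| Saturday's | 4.00 | 81.4 | 18.9 |
| Saturday's | 8.00 | 71.6 | 28.6 |
| Saturday's | 10.0 | 67.7 | 32.9 |
| Saturday's | 15.0 | 61.7 | 38.4 |
| Saturday's | 20.0 | 56.6 | 43.2 |

(standard deviation of a reading: 0.3 percentage points)

* part of the electrophile that has reacted at the end, gamma
* part of the electrophile that has reacted at the end, epsilon
* what raising the concentration of nucleophile from its lowest to its highest value here does to the part of the electrophile that has reacted (changes below 5 percentage points count as none) (it falls / no change / it rises)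

- the earlier runs were read with a standard deviation of 0.3 percentage points

Saturday's run, with c(nucleophile) at 2.3 M, reached L = 0.569 at the same reading. So the gain in L per molar of nucleophile charged, with electrophile and impurity held, was g = 0.310 /M, my slope. Monday's run, not used for g, read 0.460 against 0.476 on the line, so I used the line. On that line gamma gave L = 0.693, or 50.0 % reacted, and epsilon gave L = 0.259, or 22.8 %. But those figures belong to 20.0 h, and Sunday's run still lost 1.7 points over its last interval, so I held them as low.

The forecast, for 25 h, gave 55 % (51 % to 60 %) for gamma and 23 % (20.5 % to 25 %) for epsilon, and for the trend it rises: “The yield therefore depends on the nucleophile in excess of the impurity”.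

The flasks gave 54.4 % for gamma and 24.4 % for epsilon; the trend was it rises, by 30 points.

    electrophile + nucleophile → acid set free + product (k = 0.0300 /M/h)
    nucleophile + acid set free ⇌ protonated nucleophile, settled at all times (K = 450 /M)
    nucleophile + protic impurity → quenched reagent (k = 0.160 /M/h)

The forecast held, and between epsilon and gamma the slope came to 0.361 /M at 25 h, against my g. Gamma reached 54.4 % against epsilon's 24.4 %, and the main reason is its higher charge of nucleophile. Of that charge, gamma ended with 18.2 % free, while epsilon's nucleophile, the limiting reagent there, ended at 6.49 %.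

A neighbour flask has epsilon's charges of nucleophile and protic impurity but 0.84 M of electrophile; g was read with electrophile held, so it can only repeat L = 0.259, or 22.8 %. That neighbour flask reacted 30.5 %, keeping 15 % of its nucleophile free, more than epsilon's 6.5 %.

The runs were generated by integration for an exercise, and the scatter is random.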